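I read each flask at 4.0 min, 1.50 min after the feed stopped, so the question was how long the L had been in the flask by then.

the same everywhere: L 20 mM (fed, over 2.5 min)

| flask | Q | remark | time |
|---|---|---|---|
| red | 2.6 µM | run made earlier |  |
| teal | 80 µM | run made earlier |  |
| Sunday's | 2.0 µM |  | 4.0 min |
| Friday's | 6.0 µM |  | 4.0 min |
| Monday's | 20 µM |  | 4.0 min |
| Tuesday's | 60 µM |  | 4.0 min |

| run | time / s | J / % |
|---|---|---|
| red | 10.0 | 1 |
| red | 15.0 | 2 |
| red | 20.0 | 4 |
| red | 30.0 | 1 |
| red | 50.0 | 7 |
| red | 80.0 | 17 |
| red | 120 | 24 |
| teal | 10.0 | 1 |
| teal | 20.0 | 5 |
| teal | 30.0 | 6 |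
| teal | 50.0 | 6 |
| teal | 80.0 | 13 |
| teal | 90.0 | 18 |
| teal | 120 | 20 |

(each reading ± 1.5 percentage points)

1. amount of J at the end, in percent of the L charged for Sunday's, Friday's, Monday's, Tuesday's, in this order
2. the shape of the row from first to last (hardly changes / falls all the way / falls, then rises / rises, then falls / rises all the way)

- percentages count the whole charge, also what has not yet gone in
- "hardly changes" means that all values lie within two and a half points (for a concentration: within two and a half percent of the largest)

I took the given numbers in turn. The times 4.0 min and 2.5 min are set, not read, and they enter through the mean age of the charge, the time since the average portion went in, which was 2.75 min at the reading. At 120 s the fed fraction was 80.0%, and the share of what had gone in that stood as J was: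

s, red = 24% / 80.0% = 30.0%

s, teal = 20% / 80.0% = 25.0%

One scatter in the red reading moves s by 1.9 percentage points, and the same reading also sets the gap between the runs, so it changes the tilt of the row as well as its height. The number that had to be known well was the gap between the runs: 4 points at 120 s and 4 points at 80.0 s, against a scatter of a difference of 2.1 points.

I read that gap as a slow loss, pseudo-first-order at a steady catalyst, and I assumed it proportional to c(Q), with the red run counted as free of it. The portions fed by 120 s had a mean age of 60.0 s, so:

τ = 60.0 s / ln(s, red / s, teal) = 5.48 min

I called this the drain lifetime: the time in which the teal charge of 80 µM shrinks the stock by a factor e. For another flask I took it to scale inversely with the charged c(Q):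

J at the end = s · exp(−age · c(Q) / (τ · 80 µM))

My row was 29.6%, 28.9%, 26.5%, 20.6%. Moving the teal reading by one scatter of the gap puts Tuesday's figure between 16.3% and 25.4%, still lower than Sunday's.

The forecast, made from the same runs, gave 27%, 27%, 27%, 26%, shape hardly changes, holding that “the split does not depend on Q”. My row differed from it at its far end.

The flasks gave 30.0%, 28.6%, 25.6%, 21.1%: falls all the way.

    L + Q ⇌ G + Q, rate k1*[L]*[Q] forward; the back reaction follows from the equilibrium constant (K = 26.6, k = 160 L mol⁻¹ s⁻¹)
    2 Q ⇌ E, settled at all times (K = 41000 L mol⁻¹)
    L + Q ⇌ J + Q, rate k3*[L]*[Q] forward; the back reaction follows from the equilibrium constant (K = 0.448, k = 11300 L mol⁻¹ s⁻¹)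

The forecast's numbers lay within the margin, but its shape did not. In Tuesday's flask the step from L to J ran alongside the feed, and at 2.50 min J stood at 25.8% with G at 16.0%. With the feed over, the step from L to G went on, and by 4.00 min G stood at 31.9%. My drain lifetime for Tuesday's flask, scaled on the charged c(Q), is 7.31 min, which takes J from 25.8% to 21.0% over those 1.50 min; the flask gave 21.1%. Free Q stood at 10.7 µM in Monday's flask and 21.6 µM in Tuesday's, with E holding the rest of the catalyst, so scaled from Tuesday's on free Q, my lifetime for Monday's flask comes to 14.8 min, which takes J from 27.9% to 25.2%; Monday's flask ended at 25.6%.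

(Readings and results come from a simulation with constants of no real substance; the scatter is artificial.)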